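**Retrosynthetic overview**

1. Numbering follows the C16 acid chain (C1 = ester carbon): ring B is O1–O2–C3–C4=C5–C6 and ring A is the peroxide bridging C10 and C13. Ring A is disconnected last, at both C–O bonds, to a (10E,12E)-diene and singlet oxygen.
2. Ring B is disconnected at C3–C4. C3 is an α-peroxy CH (a latent peroxycarbenium carbon) next to the ring Z-alkene C4=C5, and C6 is a peroxyketal. C4 can therefore be a (Z)-vinylsilane carbon tethered to C3 through C5–C6–O1–O2, closing the ring by ipso attack with loss of silicon.
3. The acyclic mixed peroxide for this closure comes from ketal exchange (O1–C6) between a (Z)-β-silylvinyl dimethyl ketal and methyl 3-hydroperoxy-3-methoxypropanoate.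
4. The ketal is built from (E)-hex-2-enal, iodoform, methyl but-3-enoate and ethynyltrimethylsilane by Takai olefination, B-alkyl Suzuki–Miyaura coupling, ester alkynylation, ketalisation and Lindlar reduction.
5. Order of ring formation: ring B first (C3 by a chiral Brønsted acid in the key step, C6 by ketal equilibration with separation), ring A last (cis by suprafacial cycloaddition, absolute sense by separation).

Key step: step 8

Assumption: the two rings are three methylene groups apart and are taken not to influence each other's stereochemical course, so step 10 is planned with a separation of the two cis adducts, and the antipode of the chiral acid that leads to 3R in step 8 has to be identified on the first run.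

Step 1
Reactants: 1 (E)-hex-2-enal; 2 iodoform
Product: 3 (1E,3E)-1-iodohepta-1,3-diene
Conditions: CrCl2, THF, 0 °C to rt
Reagents that add atoms: none
Why: Takai olefination, in which the geminal dichromium carbenoid formed from CHI3 and CrCl2 adds to the aldehyde and eliminates anti, forms the new C10=C11 double bond with E geometry and leaves the resident E-alkene untouched.

Step 2
Reactants: 4 methyl but-3-enoate; 3 (1E,3E)-1-iodohepta-1,3-diene
Product: 6 methyl (5E,7E)-undeca-5,7-dienoate, via borane adduct 5 (not isolated)
Conditions: 4, 9-BBN-H, THF, 0 °C to rt; then 3, PdCl2(dppf) (cat.), K3PO4, DMF/H2O, rt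
Reagents that add atoms: none
Why: Anti-Markovnikov hydroboration of the terminal alkene followed by B-alkyl Suzuki–Miyaura coupling, which proceeds with retention at the alkenyl iodide, forms the C9–C10 bond and delivers the (E,E)-diene without touching the methyl ester.

Step 3
Reactants: 6 methyl (5E,7E)-undeca-5,7-dienoate; 7 ethynyltrimethylsilane
Product: 8 (7E,9E)-1-(trimethylsilyl)trideca-7,9-dien-1-yn-3-one
Conditions: 7, n-BuLi, THF, −78 °C; BF3·OEt2; then 6, −78 °C
Reagents that add atoms: none
Why: Yamaguchi–Hirao alkynylation, in which the lithium acetylide activated by BF3·OEt2 acylates once on the methyl ester because the tetrahedral fluoroborate adduct collapses to the ynone only on work-up, introduces C4, C5 and the silyl group in one step.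

Step 4
Reactants: 8 (7E,9E)-1-(trimethylsilyl)trideca-7,9-dien-1-yn-3-one
Product: 9 trimethyl[(7E,9E)-3,3-dimethoxytrideca-7,9-dien-1-yn-1-yl]silane
Conditions: HC(OMe)3, MeOH, p-toluenesulfonic acid monohydrate (cat.), rt
Reagents that add atoms: trimethyl orthoformate, COC(OC)OC
Why: Acid-catalysed ketalisation with trimethyl orthoformate as dehydrating agent is reliable for alkynyl ketones and puts C6 at the ketal oxidation level that the later peroxyketal requires.

Step 5
Reactants: 9 trimethyl[(7E,9E)-3,3-dimethoxytrideca-7,9-dien-1-yn-1-yl]silane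
Product: 10 trimethyl[(1Z,7E,9E)-3,3-dimethoxytrideca-1,7,9-trien-1-yl]silane
Conditions: H2 (1 atm), Lindlar catalyst (Pd on CaCO3 poisoned with Pb(OAc)2), quinoline, hexane, rt
Reagents that add atoms: none
Why: Lindlar semihydrogenation delivers H2 syn to the silylalkyne and so gives the (Z)-vinylsilane, the poisoned catalyst leaving the conjugated diene alone, and as a ketal the Z-alkene has no conjugative path to isomerise.

Step 6
Reactants: 4 methyl but-3-enoate
Product: 11 methyl 3-hydroperoxy-3-methoxypropanoate (racemic)
Conditions: O3, CH2Cl2/MeOH, −78 °C; N2 purge, no reductive work-up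
Reagents that add atoms: ozone, [O-][O+]=O; methanol, CO
Why: In this ozonolysis the Criegee carbonyl oxide formed on the substituted alkene carbon is trapped by methanol as the α-methoxy hydroperoxide while the terminal carbon leaves as formaldehyde, and the new acetal carbon (the future C3) is racemic, which does not matter because it is ionised in step 8.

Step 7
Reactants: 10 trimethyl[(1Z,7E,9E)-3,3-dimethoxytrideca-1,7,9-trien-1-yl]silane; 11 methyl 3-hydroperoxy-3-methoxypropanoate
Product: 12 methyl 3-methoxy-3-{[(1Z,7E,9E)-3-methoxy-1-(trimethylsilyl)trideca-1,7,9-trien-3-yl]peroxy}propanoate (mixture of diastereomers at the two acetal carbons)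
Conditions: pyridinium p-toluenesulfonate (cat.), 4 Å molecular sieves, CH2Cl2, 0 °C
Reagents that add atoms: none
Why: In this acid-catalysed transketalisation the allylic dimethyl ketal ionises under the mild acid and the hydroperoxide, a better nucleophile than methanol, captures the oxocarbenium ion at C6 while the sieves take up methanol, the two acetal carbons being formed without control because C3 is ionised in step 8 and C6 is equilibrated in step 9.

Step 8
Reactants: 12 methyl 3-methoxy-3-{[(1Z,7E,9E)-3-methoxy-1-(trimethylsilyl)trideca-1,7,9-trien-3-yl]peroxy}propanoate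
Product: 14 methyl 2-[(3R)-6-[(4E,6E)-deca-4,6-dien-1-yl]-6-methoxy-3,6-dihydro-1,2-dioxin-3-yl]acetate as a mixture of C6 epimers, via peroxycarbenium ion 13 (not isolated)
Conditions: 3,3'-bis(2,4,6-triisopropylphenyl)-1,1'-binaphthalene-2,2'-diyl N-triflylphosphoramide (10 mol%, the enantiomer that leads to 3R), toluene, −78 to −40 °C
Reagents that add atoms: none
Why: Proposed new method: the chiral Brønsted acid ionises the C3 methoxy group of 12, and in the contact ion pair 13 the (Z)-vinylsilane carbon C4 attacks the peroxycarbenium carbon C3 ipso, after which the β-silyl cation at C5 loses Me3Si+ to the liberated methanol, so that the acid is regenerated and the C4=C5 double bond stays cis inside the new ring. The closest known reaction types are the silyl-Prins cyclisation of (Z)-vinylsilyl alcohols with aldehydes to 5,6-dihydro-2H-pyrans, Lewis acid-mediated intramolecular additions of allylsilanes to peroxycarbenium ions, and chiral-anion-directed Prins cyclisations as the model for the enantiocontrol. Ring B (O1, O2, C3, C4, C5, C6) closes in the 6-endo-trig mode with respect to the vinylsilane, the only mode open to a Z-alkene tethered through C6–O1–O2. C3 is the one stereocentre that must be fixed here and it is controlled by the chiral phosphoramidate anion, which shields one face of the (E)-peroxycarbenium ion; C6 is a ketal carbon that can epimerise under the acid and is therefore settled in step 9. The step needs ipso attack at C4 with retention of alkene geometry and use of the C3 acetal in the presence of the C6 peroxyketal: silicon directs the electrophile to C4 by stabilising charge at C5 and then leaves, while ionisation at C6 is reversible and has no productive outlet, so the material should funnel through the irreversible C3–C4 closure.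

Step 9
Reactants: 14 methyl 2-[(3R)-6-[(4E,6E)-deca-4,6-dien-1-yl]-6-methoxy-3,6-dihydro-1,2-dioxin-3-yl]acetate (C6 epimers)
Product: 15 methyl 2-[(3R,6S)-6-[(4E,6E)-deca-4,6-dien-1-yl]-6-methoxy-3,6-dihydro-1,2-dioxin-3-yl]acetate
Conditions: camphor-10-sulfonic acid (cat.), MeOH, 0 °C; chromatography on silica; (6R)-epimer resubjected
Reagents that add atoms: methanol, CO
Why: Acid-catalysed ketal exchange in methanol, which ionises the allylic peroxyketal reversibly to the ring peroxycarbenium ion, epimerises C6 alone, and because the two C6 epimers are ring diastereomers separable on silica and the (6R)-epimer can be resubjected, C6 is set as S under thermodynamic control with recycling while C3 stays fixed.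

Step 10
Reactants: 15 methyl 2-[(3R,6S)-6-[(4E,6E)-deca-4,6-dien-1-yl]-6-methoxy-3,6-dihydro-1,2-dioxin-3-yl]acetate
Product: 16 methyl 2-[(3R,6S)-6-methoxy-6-{3-[(3R,6S)-6-propyl-3,6-dihydro-1,2-dioxin-3-yl]propyl}-3,6-dihydro-1,2-dioxin-3-yl]acetate (target)
Conditions: O2, 5,10,15,20-tetraphenylporphyrin (cat.), visible light, CH2Cl2, 0 °C; preparative HPLC on a chiral stationary phase
Reagents that add atoms: dioxygen, O=O
Why: In this sensitised photooxygenation singlet oxygen adds in a suprafacial [4+2] cycloaddition to the s-cis conformer of the (E,E)-diene, which sets C10 and C13 cis and leaves the electron-poor ring-B alkene alone, and since ring B cannot bias the two diene faces the (10R,13S) adduct is separated from its (10S,13R) diastereomer by the chiral-phase HPLC.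

**Compound list**

1 | (E)-hex-2-enal | CCC/C=C/C=O | starting material
2 | iodoform (triiodomethane) | IC(I)I | starting material
3 | (1E,3E)-1-iodohepta-1,3-diene | CCC/C=C/C=C/I | intermediate
4 | methyl but-3-enoate | C=CCC(=O)OC | starting material
5 | methyl 4-(9-borabicyclo[3.3.1]nonan-9-yl)butanoate (not isolated) | COC(=O)CCCB1C2CCCC1CCC2 | intermediate
6 | methyl (5E,7E)-undeca-5,7-dienoate | CCC/C=C/C=C/CCCC(=O)OC | intermediate
7 | ethynyltrimethylsilane | C#C[Si](C)(C)C | starting material
8 | (7E,9E)-1-(trimethylsilyl)trideca-7,9-dien-1-yn-3-one | CCC/C=C/C=C/CCCC(=O)C#C[Si](C)(C)C | intermediate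
9 | trimethyl[(7E,9E)-3,3-dimethoxytrideca-7,9-dien-1-yn-1-yl]silane | CCC/C=C/C=C/CCCC(OC)(OC)C#C[Si](C)(C)C | intermediate
10 | trimethyl[(1Z,7E,9E)-3,3-dimethoxytrideca-1,7,9-trien-1-yl]silane | CCC/C=C/C=C/CCCC(OC)(OC)/C=C\[Si](C)(C)C | intermediate
11 | methyl 3-hydroperoxy-3-methoxypropanoate (racemic) | COC(=O)CC(OC)OO | intermediate
12 | methyl 3-methoxy-3-{[(1Z,7E,9E)-3-methoxy-1-(trimethylsilyl)trideca-1,7,9-trien-3-yl]peroxy}propanoate (both acetal carbons unassigned, mixture) | CCC/C=C/C=C/CCCC(OC)(OOC(OC)CC(=O)OC)/C=C\[Si](C)(C)C | intermediate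
13 | peroxycarbenium ion formed from 12 by loss of the C3 methoxy group, paired with the phosphoramidate anion (not isolated) | CCC/C=C/C=C/CCCC(OC)(O[O+]=CCC(=O)OC)/C=C\[Si](C)(C)C | intermediate
14 | methyl 2-[(3R)-6-[(4E,6E)-deca-4,6-dien-1-yl]-6-methoxy-3,6-dihydro-1,2-dioxin-3-yl]acetate (C6 epimers, C6 drawn without configuration) | CCC/C=C/C=C/CCCC1(OC)C=C[C@@H](CC(=O)OC)OO1 | intermediate
15 | methyl 2-[(3R,6S)-6-[(4E,6E)-deca-4,6-dien-1-yl]-6-methoxy-3,6-dihydro-1,2-dioxin-3-yl]acetate | CCC/C=C/C=C/CCC[C@@]1(OC)C=C[C@@H](CC(=O)OC)OO1 | intermediate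
16 | methyl 2-[(3R,6S)-6-methoxy-6-{3-[(3R,6S)-6-propyl-3,6-dihydro-1,2-dioxin-3-yl]propyl}-3,6-dihydro-1,2-dioxin-3-yl]acetate | CCC[C@H]1C=C[C@@H](CCC[C@@]2(OC)C=C[C@@H](CC(=O)OC)OO2)OO1 | target

**Step count and risks**

Total step count: 10. Longest linear sequence: 9 steps (steps 1 to 5 and 7 to 10); step 6 is a one-step branch.

Steps most likely to fail:

1. Step 8 (Proposed new method). Two processes may defeat it. First, C–C bond formation may be slow because the vinylsilane is flanked by the electron-poor ketal carbon, so that reversible ionisation at C6 drains material into cleavage of the peroxide (loss of the hydroperoxide or Hock-type fragmentation). Second, facial discrimination by the chiral anion may be poor. The fallback uses known chemistry and closes ring B through the O2–C3 bond instead. It sets out from 9. Removal of the silyl group (K2CO3, MeOH) gives the terminal alkyne (7E,9E)-3,3-dimethoxytrideca-7,9-dien-1-yne F1. Sonogashira coupling with methyl (E)-3-iodoacrylate (PdCl2(PPh3)2, CuI, Et3N) gives methyl (2E,10E,12E)-6,6-dimethoxyhexadeca-2,10,12-trien-4-ynoate F2. Lindlar semihydrogenation gives methyl (2E,4Z,10E,12E)-6,6-dimethoxyhexadeca-2,4,10,12-tetraenoate F3. Exchange of one methoxy group for hydrogen peroxide (ethereal H2O2, pyridinium p-toluenesulfonate) gives methyl (2E,4Z,10E,12E)-6-hydroperoxy-6-methoxyhexadeca-2,4,10,12-tetraenoate F4. Diethylamine in 2,2,2-trifluoroethanol then closes ring B by intramolecular 6-exo-trig peroxy-Michael addition to C3 and gives racemic methyl 2-[6-[(4E,6E)-deca-4,6-dien-1-yl]-6-methoxy-3,6-dihydro-1,2-dioxin-3-yl]acetate F5. F5 is equilibrated as in step 9, the (3R,6S)-enantiomer is separated from its antipode on a chiral stationary phase, and the route is rejoined at 15.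

2. Step 10. Both diene faces should be attacked at comparable rates, ene reaction at the allylic C9 and C14 hydrogens may compete, and the two remote diastereomers may co-elute. The fallback moves the cycloaddition ahead of all other peroxide chemistry and resolves a small racemate instead. It sets out from 10. Sensitised photooxygenation gives racemic trimethyl[(1Z)-3,3-dimethoxy-6-(cis-6-propyl-3,6-dihydro-1,2-dioxin-3-yl)hex-1-en-1-yl]silane F6. Its enantiomers are separated on a chiral stationary phase to give trimethyl[(1Z)-3,3-dimethoxy-6-[(3R,6S)-6-propyl-3,6-dihydro-1,2-dioxin-3-yl]hex-1-en-1-yl]silane F7. Ketal exchange with 11 under the conditions of step 7 gives methyl 3-methoxy-3-{[(1Z)-3-methoxy-6-[(3R,6S)-6-propyl-3,6-dihydro-1,2-dioxin-3-yl]-1-(trimethylsilyl)hex-1-en-3-yl]peroxy}propanoate F8. The conditions of step 8 give methyl 2-[(3R)-6-methoxy-6-{3-[(3R,6S)-6-propyl-3,6-dihydro-1,2-dioxin-3-yl]propyl}-3,6-dihydro-1,2-dioxin-3-yl]acetate as C6 epimers F9. The equilibration and separation of step 9 then end at 16.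

3. Step 7. Acid-induced loss of methanol or hydrogen peroxide from the α-methoxy hydroperoxide 11 and double exchange at C6 may consume both partners. The fallback reverses the roles of the two components. It sets out from 10. Exchange of one methoxy group for hydrogen peroxide (ethereal H2O2, pyridinium p-toluenesulfonate, 0 °C) gives trimethyl[(1Z,7E,9E)-3-hydroperoxy-3-methoxytrideca-1,7,9-trien-1-yl]silane F10. Base-catalysed conjugate addition of this tertiary hydroperoxide to methyl (E)-3-methoxyacrylate (Cs2CO3 cat., CH2Cl2) then forms the O2–C3 bond, and the route is rejoined at 12.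

Further compounds
F1 | step 8 | (7E,9E)-3,3-dimethoxytrideca-7,9-dien-1-yne | CCC/C=C/C=C/CCCC(OC)(OC)C#C
F2 | step 8 | methyl (2E,10E,12E)-6,6-dimethoxyhexadeca-2,10,12-trien-4-ynoate | CCC/C=C/C=C/CCCC(OC)(OC)C#C/C=C/C(=O)OC
F3 | step 8 | methyl (2E,4Z,10E,12E)-6,6-dimethoxyhexadeca-2,4,10,12-tetraenoate | CCC/C=C/C=C/CCCC(OC)(OC)/C=C\C=C\C(=O)OC
F4 | step 8 | methyl (2E,4Z,10E,12E)-6-hydroperoxy-6-methoxyhexadeca-2,4,10,12-tetraenoate (racemic) | CCC/C=C/C=C/CCCC(OC)(OO)/C=C\C=C\C(=O)OC
F5 | step 8 | methyl 2-[6-[(4E,6E)-deca-4,6-dien-1-yl]-6-methoxy-3,6-dihydro-1,2-dioxin-3-yl]acetate (racemic, ring stereocentres drawn without configuration) | CCC/C=C/C=C/CCCC1(OC)C=CC(CC(=O)OC)OO1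
F6 | step 10 | trimethyl[(1Z)-3,3-dimethoxy-6-(cis-6-propyl-3,6-dihydro-1,2-dioxin-3-yl)hex-1-en-1-yl]silane (racemic, ring stereocentres drawn without configuration) | CCCC1C=CC(CCCC(OC)(OC)/C=C\[Si](C)(C)C)OO1
F7 | step 10 | trimethyl[(1Z)-3,3-dimethoxy-6-[(3R,6S)-6-propyl-3,6-dihydro-1,2-dioxin-3-yl]hex-1-en-1-yl]silane | CCC[C@H]1C=C[C@@H](CCCC(OC)(OC)/C=C\[Si](C)(C)C)OO1
F8 | step 10 | methyl 3-methoxy-3-{[(1Z)-3-methoxy-6-[(3R,6S)-6-propyl-3,6-dihydro-1,2-dioxin-3-yl]-1-(trimethylsilyl)hex-1-en-3-yl]peroxy}propanoate (acetal carbons unassigned) | CCC[C@H]1C=C[C@@H](CCCC(OC)(OOC(OC)CC(=O)OC)/C=C\[Si](C)(C)C)OO1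
F9 | step 10 | methyl 2-[(3R)-6-methoxy-6-{3-[(3R,6S)-6-propyl-3,6-dihydro-1,2-dioxin-3-yl]propyl}-3,6-dihydro-1,2-dioxin-3-yl]acetate (C6 epimers) | CCC[C@H]1C=C[C@@H](CCCC2(OC)C=C[C@@H](CC(=O)OC)OO2)OO1
F10 | step 7 | trimethyl[(1Z,7E,9E)-3-hydroperoxy-3-methoxytrideca-1,7,9-trien-1-yl]silane (racemic) | CCC/C=C/C=C/CCCC(OC)(OO)/C=C\[Si](C)(C)C
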